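**Retrosynthetic overview**
1. Target 23 is the bis-epoxide (C1–C10 and C4–C5, both trans) of 8β-tigloyloxycostunolide 22. Removing the epoxides, the tiglate and the C11 methylene leads back to the germacra-1(10)E,4E-dienolide 16.
2. Feature used: in the ten-membered ring the C1–C10 and C4–C5 oxiranes lie on either side of the C2–C3 bridge, so C10–C1–C2–C3–C4–C5 is a masked E,Z,E-triene (15). That triene is the open 6π valence isomer of the trans-fused eudesma-1,3-diene 14, whose C5–C10 bond is the transannular bond of the target ring.
3. 14 comes from α-santonin 1: ring A is saturated to the 5α-H 3-ketone and rebuilt as the 1,3-diene (Δ1-enone, dienyl triflate, reduction). The C8 oxygen enters through the 7(11)-butenolide (SeO2), and α-face hydrogenation restores the trans-lactone.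
4. Ring order: rings A and B and the γ-lactone are taken from santonin; the ten-membered carbocycle is unveiled in step 12 by C5–C10 cleavage; the two oxiranes are closed last in step 18.

Key step: step 12

Assumption: C11 is carried from step 7 to step 14 as the 11α-H epimer that syn hydrogenation should give; its configuration is erased in step 15, so it is a spectator centre.

**Step 1**
Reactants: 1 α-santonin
Product: 2 α-tetrahydrosantonin (3-oxo-4α-methyl-5αH,11βH-eudesman-12,6α-olide)
Conditions: H2 (1 atm), 10% Pd/C, EtOAc, rt; then HCl (cat.), CHCl3, rt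
Reagents that add atoms: none
Why: Catalytic hydrogenation saturates both dienone alkenes, hydrogen reaching C4=C5 from the α-face opposite the angular 10β-methyl so that C5 becomes 5α-H (trans-decalin), and the acid treatment epimerises C4 through the enol to the equatorial 4α-methyl ketone.

**Step 2**
Reactants: 2 α-tetrahydrosantonin
Product: 3 ethylene ketal of 2 (3,3-ethylenedioxy-4α-methyl-5αH,11βH-eudesman-12,6α-olide)
Conditions: HOCH2CH2OH, p-TsOH (cat.), benzene, reflux, Dean–Stark
Reagents that add atoms: ethylene glycol, OCCO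
Why: Acid-catalysed ketalisation with azeotropic removal of water masks the only ketone, so that the lactone α-position can be deprotonated selectively in step 3 and the ketone α-positions are protected from SeO2 in step 5.

**Step 3**
Reactants: 3 ethylene ketal of 2
Product: 5 exo-methylene lactone (3,3-ethylenedioxy-5αH-eudesm-11(13)-en-12,6α-olide), via 11β-phenylseleno lactone 4 (not isolated)
Conditions: LiN(iPr)2 (LDA), THF, −78 °C; PhSeCl, −78 → −20 °C; then AcOH, 30% H2O2, 0 °C → rt
Reagents that add atoms: none
Why: The lactone enolate is selenenylated on the β-face, anti to the axial 7α-H, and the selenoxide formed on oxidation undergoes syn-elimination that can then reach only a C13 hydrogen (α-selenenylation and selenoxide elimination); any 7(11)-isomer formed alongside is the product of step 4 and is carried on.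

**Step 4**
Reactants: 5 exo-methylene lactone
Product: 6 butenolide (3,3-ethylenedioxy-5αH,6βH-eudesm-7(11)-en-12,6α-olide)
Conditions: RuHCl(CO)(PPh3)3 (5 mol %), toluene, 100 °C
Reagents that add atoms: none
Why: The divalent ruthenium hydride adds across the exocyclic alkene and β-hydride elimination toward C7 moves the double bond into the thermodynamically preferred tetrasubstituted 7(11)-butenolide (metal hydride-catalysed alkene isomerisation); C6 keeps its configuration because it is not part of the migrating system, and the neutral catalyst leaves the ketal alone.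

**Step 5**
Reactants: 6 butenolide
Product: 7 8β-hydroxy butenolide (8β-hydroxy-3,3-ethylenedioxy-5αH,6βH-eudesm-7(11)-en-12,6α-olide)
Conditions: SeO2 (1.5 equiv), pyridine (2 equiv), dry dioxane, 90 °C
Reagents that add atoms: selenium dioxide, O=[Se]=O
Why: Riley allylic oxidation (ene reaction at C11, then [2,3]-sigmatropic shift) should prefer the ring methylene C8 over the C13 methyl and the acyloxy-deactivated C6–H; because the axial 8β-H is the one aligned with the π system and oxygen returns to the same face, the new C8 stereocentre should carry an axial β-hydroxyl, which also avoids allylic strain with the C13 methyl.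

**Step 6**
Reactants: 7 8β-hydroxy butenolide
Product: 8 8β-silyl ether (8β-(tert-butyldimethylsilyloxy)-3,3-ethylenedioxy-5αH,6βH-eudesm-7(11)-en-12,6α-olide)
Conditions: TBSOTf, 2,6-lutidine, CH2Cl2, −40 → 0 °C
Reagents that add atoms: tert-butyldimethylsilyl trifluoromethanesulfonate, CC(C)(C)[Si](C)(C)OS(=O)(=O)C(F)(F)F
Why: The silyl triflate with a hindered pyridine base silylates the hindered axial secondary alcohol (silyl ether formation); the group is transparent at 254 nm, stable to base, palladium and nickel, and bulky enough to cover the β-face in steps 7 and 14.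

**Step 7**
Reactants: 8 8β-silyl ether
Product: 9 saturated lactone (8β-(tert-butyldimethylsilyloxy)-3,3-ethylenedioxy-5αH,7αH,11αH-eudesman-12,6α-olide; 13-methyl β)
Conditions: H2 (4 atm), 5% Rh/Al2O3, EtOAc, rt
Reagents that add atoms: none
Why: Heterogeneous hydrogenation delivers both hydrogens syn to the α-face because the β-face of the butenolide is covered by the axial 8β-silyloxy group and the 10β-methyl, which sets C7 (7α-H, trans-fused lactone as in santonin) and C11 (11α-H); rhodium is chosen to keep hydrogenolysis of the allylic C–O bonds low.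

**Step 8**
Reactants: 9 saturated lactone
Product: 10 3-ketone (8β-(tert-butyldimethylsilyloxy)-3-oxo-4α-methyl-5αH,7αH,11αH-eudesman-12,6α-olide)
Conditions: pyridinium p-toluenesulfonate (0.3 equiv), acetone–H2O (9:1), 55 °C
Reagents that add atoms: water, O
Why: Mild acid-catalysed ketal hydrolysis frees the ketone, while the hindered secondary silyl ether and the lactone are stable to the pyridinium salt.

**Step 9**
Reactants: 10 3-ketone
Product: 12 Δ1-enone (8β-(tert-butyldimethylsilyloxy)-3-oxo-4α-methyl-5αH,11αH-eudesm-1-en-12,6α-olide), via trimethylsilyl enol ether 11 (not isolated)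
Conditions: LiN(iPr)2 (1.1 equiv), Me3SiCl, THF, −78 °C; then Pd(OAc)2 (1.1 equiv), MeCN, rt
Reagents that add atoms: none
Why: Kinetic deprotonation takes the C2 methylene of the ketone (more acidic than the lactone C11–H and less hindered than C4–H), and the silyl enol ether is dehydrosilylated by divalent palladium through an oxa-π-allyl complex and β-hydride elimination (Saegusa–Ito oxidation) to the Δ1-enone.

**Step 10**
Reactants: 12 Δ1-enone
Product: 13 dienyl triflate (8β-(tert-butyldimethylsilyloxy)-3-(trifluoromethanesulfonyloxy)-5αH,11αH-eudesma-1,3-dien-12,6α-olide)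
Conditions: KN(SiMe3)2 (1.1 equiv), THF, −78 °C; PhNTf2, −78 → 0 °C
Reagents that add atoms: N-phenylbis(trifluoromethanesulfonimide), O=S(=O)(N(c1ccccc1)S(=O)(=O)C(F)(F)F)C(F)(F)F
Why: The enone has only one enolisable position, C4–H (C10 is quaternary), so the cross-conjugated dienolate forms cleanly and is O-sulfonylated to the 1,3-dien-3-yl triflate (enol triflate formation); the ketone proton is removed ahead of the less acidic lactone proton.

**Step 11**
Reactants: 13 dienyl triflate
Product: 14 trans-fused 1,3-diene (8β-(tert-butyldimethylsilyloxy)-5αH,11αH-eudesma-1,3-dien-12,6α-olide)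
Conditions: Pd(OAc)2 (5 mol %), PPh3 (10 mol %), Bu3N, HCO2H, DMF, 60 °C; product kept under argon
Reagents that add atoms: none
Why: Zerovalent palladium inserts into the C–OTf bond, formate transfers hydride with loss of CO2, and reductive elimination forms the C3–H bond without moving either double bond (palladium-catalysed formate reduction of an enol triflate).

**Step 12**
Reactants: 14 trans-fused 1,3-diene
Product: 15 triene (8β-(tert-butyldimethylsilyloxy)-11αH-germacra-1(10)E,2Z,4E-trien-12,6α-olide), kept as a cold solution
Conditions: hν (254 nm, low-pressure Hg lamp, quartz), degassed MeOH–THF (4:1), −40 °C, to the photostationary state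
Reagents that add atoms: none
Why: Absorption by the cisoid ring-A diene, the only chromophore at 254 nm, leads from the singlet excited state to a concerted conrotatory 6π electrocyclic ring opening that cleaves the C5–C10 σ bond; the closest known reaction type is the photochemical opening of trans-fused bicyclo[4.4.0]deca-2,4-dienes to cyclodeca-1,3,5-trienes, the same process as provitamin D to previtamin D. No ring is closed by bond formation: the ten-membered carbocycle appears because the bond shared by rings A and B is cut, so this is an electrocyclic ring expansion and has no cyclisation mode. No stereocentre is created and C6, C7, C8 and C11 are untouched; the geometry of the three alkenes follows from the trans ring fusion, whose equatorial ring bonds C5–C6 and C10–C9 turn outward in the conrotatory motion dictated by the helical twist of the diene while 5α-H and the 10β-methyl turn inward, giving 1(10)E, 2Z and 4E. The step needs this sense of rotation, which the trans fusion secures, and it needs the triene to survive: the low temperature suppresses thermal disrotatory reclosure (which would lead to the cis-fused diene), and irradiation is stopped at the stationary state to limit secondary photoisomerisation, with recovered 14 irradiated again.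

**Step 13**
Reactants: 15 triene
Product: 16 dienolide (8β-(tert-butyldimethylsilyloxy)-11αH-germacra-1(10)E,4E-dien-12,6α-olide)
Conditions: H2 (1 atm), Raney Ni (W-2), MeOH–THF, −20 °C, directly on the cold photolysate
Reagents that add atoms: none
Why: Low-temperature heterogeneous hydrogenation should take the central cis-disubstituted alkene, the least substituted and most exposed of the three, while the two methyl-bearing trisubstituted E-alkenes are shielded; once C2=C3 is saturated the ring can no longer reclose.

**Step 14**
Reactants: 16 dienolide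
Product: 17 α-bromo lactone (11α-bromo-8β-(tert-butyldimethylsilyloxy)-germacra-1(10)E,4E-dien-12,6α-olide; 13-methyl β)
Conditions: LiN(iPr)2 (1.3 equiv), THF, −78 °C; BrCCl2CCl2Br, −78 → −20 °C
Reagents that add atoms: 1,2-dibromo-1,1,2,2-tetrachloroethane, ClC(Cl)(Br)C(Cl)(Cl)Br
Why: The exposed 11α-H is removed and the lactone enolate is brominated by halophilic attack on the α-face, anti to the 8β-silyloxy group that covers the β-face, which sets C11 with bromine cis to 7α-H (α-bromination of an ester enolate); the reagent is not electrophilic toward the ring alkenes.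

**Step 15**
Reactants: 17 α-bromo lactone
Product: 18 silylated α-methylene lactone (8β-(tert-butyldimethylsilyloxy)-germacra-1(10)E,4E,11(13)-trien-12,6α-olide)
Conditions: DBU (3 equiv), toluene, 60 °C
Reagents that add atoms: none
Why: E2 elimination needs an antiperiplanar hydrogen, and since 7α-H is syn to the α-bromine only the C13 methyl can supply it, so the exocyclic α-methylene lactone should form and not the 7(11)-butenolide (amidine-mediated dehydrobromination); the temperature stays well below that of the Cope rearrangement of the 1(10),4-diene.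

**Step 16**
Reactants: 18 silylated α-methylene lactone
Product: 19 eupatolide (8β-hydroxygermacra-1(10)E,4E,11(13)-trien-12,6α-olide)
Conditions: Bu4NF (1.5 equiv), AcOH (1.5 equiv), THF, 0 °C → rt
Reagents that add atoms: none
Why: Fluoride cleaves the Si–O bond and the acetic acid buffer keeps the medium near neutral, so the α-methylene lactone is spared conjugate addition and the acid-sensitive 1(10),4-diene is spared transannular cyclisation (fluoride desilylation).

**Step 17**
Reactants: 19 eupatolide; 20 tiglic acid
Product: 22 eupatolide tiglate (8β-tigloyloxygermacra-1(10)E,4E,11(13)-trien-12,6α-olide), via tiglic 2,4,6-trichlorobenzoic anhydride 21 (not isolated)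
Conditions: 20, 2,4,6-Cl3C6H2COCl, Et3N, toluene, rt; then 19, DMAP, rt → 40 °C
Reagents that add atoms: none
Why: Yamaguchi esterification: the mixed anhydride is attacked at the less hindered tigloyl carbonyl through the acylpyridinium ion, which acylates the hindered 8β-alcohol without changing the E geometry of the tiglate or any stereocentre.

**Step 18**
Reactants: 22 eupatolide tiglate
Product: 23 target (1β,10α:4α,5β-diepoxy-8β-tigloyloxygermacr-11(13)-en-12,6α-olide)
Conditions: mCPBA (2.4 equiv), NaHCO3, CH2Cl2, 0 °C → rt
Reagents that add atoms: meta-chloroperoxybenzoic acid, OOC(=O)c1cccc(Cl)c1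
Why: Prilezhaev epoxidation is confined to the two electron-rich trisubstituted ring alkenes (the tiglate and α-methylene lactone alkenes are electron-poor), each attacked on its outer face in the crown conformation in which C14 and C15 are syn and the alkene planes stand perpendicular to the ring, which sets C1/C10 as 1β,10α and C4/C5 as 4α,5β; the E geometry makes both oxiranes trans, and the bicarbonate buffer suppresses acid-induced transannular cyclisation of the monoepoxide.

**Compound list**
1 | (−)-α-santonin (3-oxoeudesma-1,4-dien-12,6α-olide; 6β-H, 7α-H, 10β-methyl, 11β-H) | C[C@H]1[C@@H]2CC[C@]3(C=CC(=O)C(=C3[C@H]2OC1=O)C)C | starting material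
2 | α-tetrahydrosantonin (3-oxo-4α-methyl-5αH,11βH-eudesman-12,6α-olide) | C[C@@H]1C(=O)O[C@H]2[C@H]1CC[C@@]1(C)CCC(=O)[C@@H](C)[C@H]21 | intermediate
3 | 3,3-ethylenedioxy-4α-methyl-5αH,11βH-eudesman-12,6α-olide | C[C@@H]1C(=O)O[C@H]2[C@H]1CC[C@@]1(C)CCC3(OCCO3)[C@@H](C)[C@H]21 | intermediate
4 | 3,3-ethylenedioxy-11β-phenylseleno-5αH-eudesman-12,6α-olide (13-methyl α) | C[C@]1([Se]c3ccccc3)C(=O)O[C@H]2[C@H]1CC[C@@]1(C)CCC3(OCCO3)[C@@H](C)[C@H]21 | intermediate
5 | 3,3-ethylenedioxy-5αH-eudesm-11(13)-en-12,6α-olide | C=C1C(=O)O[C@H]2[C@H]1CC[C@@]1(C)CCC3(OCCO3)[C@@H](C)[C@H]21 | intermediate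
6 | 3,3-ethylenedioxy-5αH,6βH-eudesm-7(11)-en-12,6α-olide | CC1=C2CC[C@@]3(C)CCC4(OCCO4)[C@@H](C)[C@@H]3[C@H]2OC1=O | intermediate
7 | 8β-hydroxy-3,3-ethylenedioxy-5αH,6βH-eudesm-7(11)-en-12,6α-olide | CC1=C2[C@H](O)C[C@@]3(C)CCC4(OCCO4)[C@@H](C)[C@@H]3[C@H]2OC1=O | intermediate
8 | 8β-(tert-butyldimethylsilyloxy)-3,3-ethylenedioxy-5αH,6βH-eudesm-7(11)-en-12,6α-olide | CC1=C2[C@H](O[Si](C)(C)C(C)(C)C)C[C@@]3(C)CCC4(OCCO4)[C@@H](C)[C@@H]3[C@H]2OC1=O | intermediate
9 | 8β-(tert-butyldimethylsilyloxy)-3,3-ethylenedioxy-5αH,7αH,11αH-eudesman-12,6α-olide | C[C@H]1C(=O)O[C@H]2[C@H]1[C@H](O[Si](C)(C)C(C)(C)C)C[C@@]1(C)CCC3(OCCO3)[C@@H](C)[C@H]21 | intermediate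
10 | 8β-(tert-butyldimethylsilyloxy)-3-oxo-4α-methyl-5αH,7αH,11αH-eudesman-12,6α-olide | C[C@H]1C(=O)O[C@H]2[C@H]1[C@H](O[Si](C)(C)C(C)(C)C)C[C@@]1(C)CCC(=O)[C@@H](C)[C@H]21 | intermediate
11 | 8β-(tert-butyldimethylsilyloxy)-3-trimethylsilyloxy-5αH,11αH-eudesm-2-en-12,6α-olide | C[C@H]1C(=O)O[C@H]2[C@H]1[C@H](O[Si](C)(C)C(C)(C)C)C[C@@]1(C)CC=C(O[Si](C)(C)C)[C@@H](C)[C@H]21 | intermediate
12 | 8β-(tert-butyldimethylsilyloxy)-3-oxo-4α-methyl-5αH,11αH-eudesm-1-en-12,6α-olide | C[C@H]1C(=O)O[C@H]2[C@H]1[C@H](O[Si](C)(C)C(C)(C)C)C[C@@]1(C)C=CC(=O)[C@@H](C)[C@H]21 | intermediate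
13 | 8β-(tert-butyldimethylsilyloxy)-3-(trifluoromethanesulfonyloxy)-5αH,11αH-eudesma-1,3-dien-12,6α-olide | C[C@H]1C(=O)O[C@H]2[C@H]1[C@H](O[Si](C)(C)C(C)(C)C)C[C@@]1(C)C=CC(OS(=O)(=O)C(F)(F)F)=C(C)[C@H]21 | intermediate
14 | 8β-(tert-butyldimethylsilyloxy)-5αH,11αH-eudesma-1,3-dien-12,6α-olide (10β-methyl, trans-fused) | C[C@H]1C(=O)O[C@H]2[C@H]1[C@H](O[Si](C)(C)C(C)(C)C)C[C@@]1(C)C=CC=C(C)[C@H]21 | intermediate
15 | 8β-(tert-butyldimethylsilyloxy)-11αH-germacra-1(10)E,2Z,4E-trien-12,6α-olide | C[C@H]1C(=O)O[C@H]2[C@H]1[C@H](O[Si](C)(C)C(C)(C)C)C/C(C)=C/C=C\C(C)=C\2 | intermediate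
16 | 8β-(tert-butyldimethylsilyloxy)-11αH-germacra-1(10)E,4E-dien-12,6α-olide | C[C@H]1C(=O)O[C@H]2[C@H]1[C@H](O[Si](C)(C)C(C)(C)C)C/C(C)=C/CC/C(C)=C/2 | intermediate
17 | 11α-bromo-8β-(tert-butyldimethylsilyloxy)-germacra-1(10)E,4E-dien-12,6α-olide (13-methyl β) | C[C@@]1(Br)C(=O)O[C@H]2[C@H]1[C@H](O[Si](C)(C)C(C)(C)C)C/C(C)=C/CC/C(C)=C/2 | intermediate
18 | 8β-(tert-butyldimethylsilyloxy)-germacra-1(10)E,4E,11(13)-trien-12,6α-olide | C=C1C(=O)O[C@H]2[C@H]1[C@H](O[Si](C)(C)C(C)(C)C)C/C(C)=C/CC/C(C)=C/2 | intermediate
19 | eupatolide (8β-hydroxygermacra-1(10)E,4E,11(13)-trien-12,6α-olide) | C=C1C(=O)O[C@H]2[C@H]1[C@H](O)C/C(C)=C/CC/C(C)=C/2 | intermediate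
20 | tiglic acid ((E)-2-methylbut-2-enoic acid) | C/C=C(\C)C(=O)O | starting material
21 | (E)-2-methylbut-2-enoic 2,4,6-trichlorobenzoic anhydride | C/C=C(\C)C(=O)OC(=O)c1c(Cl)cc(Cl)cc1Cl | intermediate
22 | 8β-tigloyloxygermacra-1(10)E,4E,11(13)-trien-12,6α-olide | C=C1C(=O)O[C@H]2[C@H]1[C@H](OC(=O)/C(C)=C/C)C/C(C)=C/CC/C(C)=C/2 | intermediate
23 | (1R,4R,5R,6S,7R,8R,10R)-1β,10α:4α,5β-diepoxy-8β-tigloyloxygermacr-11(13)-en-12,6α-olide | C=C1C(=O)O[C@H]2[C@H]1[C@H](OC(=O)/C(C)=C/C)C[C@@]1(C)O[C@@H]1CC[C@@]1(C)O[C@H]21 | target

**Step count**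
Total: 18 steps. Longest linear sequence: 18 steps (1 → 23); tiglic acid 20 enters in step 17.

**Steps most likely to fail**

Step 5 (allylic oxidation). The ene reaction may take the C6 or C13 hydrogen instead of C8–H, may stall on the electron-poor alkene, or may deliver oxygen without facial control. The fallback separates site and face. It sets out from 6: oxidation of the allylic methylene to the ketone with Rh2(cap)4 (cap = caprolactamate, cat.) and t-BuOOH in CH2Cl2 at rt gives the 8-oxo butenolide F1. Luche reduction (NaBH4, CeCl3·7H2O, MeOH, −78 °C) then delivers hydride to the α-face, the β-face being blocked by the syn-axial 10β-methyl, so that the axial 8β-alcohol results and the route is rejoined at 7.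

Step 7 (hydrogenation of the butenolide). The tetrasubstituted alkene beside the axial silyl ether may resist hydrogen uptake, or hydrogenolysis of the allylic C–O bonds may compete. The fallback makes the alkene more reactive before reducing it. It sets out from 7: Dess–Martin oxidation gives the 8-oxo butenolide F1, whose doubly activated alkene should take up hydrogen readily from the α-face (H2 1 atm, Pd/C, EtOAc) to give the 8-oxo lactone F2. C7 is now α to the ketone and can settle in the trans-lactone arrangement. KB(s-Bu)3H (K-Selectride) in THF at −78 °C attacks from the equatorial α-side to give the axial 8β-alcohol F3, and silylation (TBSOTf, 2,6-lutidine) rejoins the route at 9.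

Step 14 (bromination, with its consequence in step 15). If bromine enters the β-face instead, it ends up anti to 7α-H, and the E2 step would then remove H7 and return the 7(11)-butenolide. The fallback uses an elimination with the opposite geometric demand. It sets out from 16: the enolate (LiN(iPr)2, THF, −78 °C) is selenenylated with PhSeSePh and HMPA, which does not add to the ring alkenes, to give the 11β-phenylselenide F4. Oxidation (30% H2O2, pyridine, CH2Cl2, 0 °C) triggers selenoxide syn-elimination, which from the β-face can reach only a C13 hydrogen, and the route is rejoined at 18.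

**Further compounds**
F1 | step 5 | 3,3-ethylenedioxy-8-oxo-5αH,6βH-eudesm-7(11)-en-12,6α-olide | CC1=C2C(=O)C[C@@]3(C)CCC4(OCCO4)[C@@H](C)[C@@H]3[C@H]2OC1=O
F2 | step 7 | 3,3-ethylenedioxy-8-oxo-5αH,7αH,11αH-eudesman-12,6α-olide | C[C@H]1C(=O)O[C@H]2[C@H]1C(=O)C[C@@]1(C)CCC3(OCCO3)[C@@H](C)[C@H]21
F3 | step 7 | 8β-hydroxy-3,3-ethylenedioxy-5αH,7αH,11αH-eudesman-12,6α-olide | C[C@H]1C(=O)O[C@H]2[C@H]1[C@H](O)C[C@@]1(C)CCC3(OCCO3)[C@@H](C)[C@H]21
F4 | step 14 | 11β-phenylseleno-8β-(tert-butyldimethylsilyloxy)-germacra-1(10)E,4E-dien-12,6α-olide (13-methyl α) | C[C@]1([Se]c3ccccc3)C(=O)O[C@H]2[C@H]1[C@H](O[Si](C)(C)C(C)(C)C)C/C(C)=C/CC/C(C)=C/2
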